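**Retrosynthetic overview**

1. Target 25 ⇐ tris-benzyl ether 24 (one hydrogenolysis) ⇐ benzo-fused bicyclo[2.2.0]hexane 21. Ring B appears when the central C1–C4 bond of 21, a bond absent from the target and made only to be broken, is cleaved with release of the strain of two four-membered rings.
2. 21 ⇐ aryne 20 + (S)-1-silyloxycyclobutene 18 by [2+2] cycloaddition, which makes C4–C4a and C1–C8a in one event (tetralone numbering). Steps 12 and 13 together amount to insertion of the ring A aryne into the C(=O)–CH2 bond of a cyclobutanone.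
3. Enabling feature: O8 of ring A sits on the carbon next to the ring-fusion atom C8a, so the C4a≡C8a aryne is a 3-alkoxyaryne polarised to take the nucleophilic enol ether CH at C4a and the oxygen-bearing carbon at C8a. Ring B is then exactly the four carbons C1–C4 of a 3-oxygenated cyclobutanone plus these two aryne carbons.
4. C3 stereocentre ⇐ enantiotopos-selective deprotonation of 3-(benzyloxy)cyclobutanone 16. Aryne precursor 15 ⇐ symmetric 5-(3-methylbutyl)resorcinol 4 (iodination between the oxygens, ortho-formylation, differentiation of the two hydroxyls).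
5. Order of rings: ring A (from a benzene building block) → pyranone ring C (aldehyde → dioxinone → acylketene, steps 7–9) → two temporary four-membered rings (step 12) → ring B (step 13).

Key step: step 12

Assumption: the (R,R) antipode of the lithium amide in step 11 is taken to give the (S)-enol ether 18; the sense of induction for this substrate rests on analogy, and the (S,S) base would be used instead if it proved opposite.

**Route**

Step 1
Reactants: 1 3,5-dimethoxybenzyl bromide; 2 isobutylmagnesium bromide
Product: 3 1,3-dimethoxy-5-(3-methylbutyl)benzene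
Conditions: Li2CuCl4 (cat.), THF, −20 → 0 °C
Reagents that add atoms: none
Why: Copper-catalysed sp3–sp3 coupling of a Grignard reagent with a benzylic bromide (Kochi-type coupling) should install the 3-methylbutyl chain.

Step 2
Reactants: 3 1,3-dimethoxy-5-(3-methylbutyl)benzene
Product: 4 5-(3-methylbutyl)benzene-1,3-diol
Conditions: BBr3, CH2Cl2, −78 °C → rt
Reagents that add atoms: none
Why: Lewis acid ether cleavage with BBr3 should remove both aryl methyl groups, as in the standard preparation of 5-alkylresorcinols.

Step 3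
Reactants: 4 5-(3-methylbutyl)benzene-1,3-diol
Product: 5 2-iodo-5-(3-methylbutyl)benzene-1,3-diol
Conditions: I2, NaHCO3, H2O–THF, 0 °C
Reagents that add atoms: iodine, II
Why: Electrophilic aromatic iodination under bicarbonate (phenoxide) conditions should go to C2 between the two hydroxyls, as in the preparation of 2-iodoresorcinol, helped here by the alkyl group that shields C4 and C6.

Step 4
Reactants: 5 2-iodo-5-(3-methylbutyl)benzene-1,3-diol
Product: 6 2,4-dihydroxy-3-iodo-6-(3-methylbutyl)benzaldehyde
Conditions: MgCl2, Et3N, (CH2O)n, MeCN, 80 °C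
Reagents that add atoms: formaldehyde (as paraformaldehyde), C=O
Why: Magnesium-mediated ortho-formylation of a phenol (Casnati–Skattebøl reaction) can give only one monoaldehyde, because C2 is blocked by iodine and C4 and C6 are equivalent by symmetry.

Step 5
Reactants: 6 2,4-dihydroxy-3-iodo-6-(3-methylbutyl)benzaldehyde
Product: 7 4-(benzyloxy)-2-hydroxy-3-iodo-6-(3-methylbutyl)benzaldehyde
Conditions: BnBr, K2CO3, acetone, rt
Reagents that add atoms: benzyl bromide, BrCc1ccccc1
Why: Williamson etherification should be selective for the 4-hydroxyl, since the 2-hydroxyl is held in a hydrogen bond to the aldehyde and is the less acidic and less nucleophilic of the two.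

Step 6
Reactants: 7 4-(benzyloxy)-2-hydroxy-3-iodo-6-(3-methylbutyl)benzaldehyde
Product: 8 3-(benzyloxy)-6-formyl-2-iodo-5-(3-methylbutyl)phenyl trifluoromethanesulfonate
Conditions: Tf2O, pyridine, CH2Cl2, 0 °C
Reagents that add atoms: trifluoromethanesulfonic anhydride, O=S(=O)(OS(=O)(=O)C(F)(F)F)C(F)(F)F
Why: O-Sulfonylation of the remaining phenol should give the aryl triflate that later serves as the leaving group of the aryne precursor.

Step 7
Reactants: 8 3-(benzyloxy)-6-formyl-2-iodo-5-(3-methylbutyl)phenyl trifluoromethanesulfonate; 9 2,2,6-trimethyl-4H-1,3-dioxin-4-one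
Product: 11 3-(benzyloxy)-6-[2-(2,2-dimethyl-4-oxo-4H-1,3-dioxin-6-yl)-1-hydroxyethyl]-2-iodo-5-(3-methylbutyl)phenyl trifluoromethanesulfonate (racemic), via lithium dienolate 10 (not isolated)
Conditions: LiN(i-Pr)2, THF, −78 °C; then 8, −78 °C; AcOH quench at −78 °C
Reagents that add atoms: none
Why: Vinylogous aldol addition of the dioxinone dienolate through its γ-carbon to the hindered but reactive aldehyde should give the carbinol as a racemate, which is of no consequence because this centre is oxidised away in step 8.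

Step 8
Reactants: 11 (racemic carbinol)
Product: 12 3-(benzyloxy)-6-[2-(2,2-dimethyl-4-oxo-4H-1,3-dioxin-6-yl)acetyl]-2-iodo-5-(3-methylbutyl)phenyl trifluoromethanesulfonate
Conditions: Dess–Martin periodinane, CH2Cl2, rt
Reagents that add atoms: none
Why: Dess–Martin oxidation of the benzylic alcohol should give the aryl ketone under neutral conditions that leave iodide, triflate and dioxinone untouched.

Step 9
Reactants: 12 (keto dioxinone)
Product: 14 3-(benzyloxy)-6-(4-hydroxy-2-oxo-2H-pyran-6-yl)-2-iodo-5-(3-methylbutyl)phenyl trifluoromethanesulfonate, via acylketene 13 (not isolated)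
Conditions: toluene, 110 °C
Reagents that add atoms: none
Why: Thermal retro-[4+2] of the dioxinone releases acetone and an acylketene, which should cyclise through the enol oxygen of the aryl ketone to the 4-hydroxy-2-pyranone (dioxinone thermolysis–acylketene cyclisation).

Step 10
Reactants: 14 (hydroxypyranone)
Product: 15 3-(benzyloxy)-6-[4-(benzyloxy)-2-oxo-2H-pyran-6-yl]-2-iodo-5-(3-methylbutyl)phenyl trifluoromethanesulfonate
Conditions: BnOH, PPh3, DIAD, THF, 0 °C → rt
Reagents that add atoms: benzyl alcohol, OCc1ccccc1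
Why: Mitsunobu O-alkylation of the acidic 4-hydroxy-2-pyranone should give the 4-benzyl ether under neutral conditions that spare the triflate.

Step 11
Reactants: 16 3-(benzyloxy)cyclobutan-1-one
Product: 18 (S)-{[3-(benzyloxy)cyclobut-1-en-1-yl]oxy}trimethylsilane, via lithium enolate 17 (not isolated)
Conditions: LiN[(R)-CH(Me)Ph]2 (from the amine and n-BuLi), Me3SiCl (internal quench), THF, −100 °C
Reagents that add atoms: chlorotrimethylsilane, C[Si](C)(C)Cl
Why: Enantioselective deprotonation of a prochiral 3-substituted cyclobutanone by a C2-symmetric chiral lithium amide (Simpkins–Koga-type desymmetrisation) selects one of the two enantiotopic α-CH2 groups, which fixes C3 as (S), and the internal silyl quench should trap the β-benzyloxy enolate before it can eliminate.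

Step 12
Reactants: 15 (2-iodoaryl triflate); 18 (S)-silyl enol ether (2.5 equiv)
Product: 21 3,9-bis(benzyloxy)-6-[4-(benzyloxy)-2-oxo-2H-pyran-6-yl]-5-(3-methylbutyl)-1-(trimethylsilyloxy)tricyclo[6.2.0.0(2,7)]deca-2,4,6-triene (cis-fused, arene anti to the C9 benzyloxy group, C9 as in 18), via arylmagnesium chloride 19 (not isolated), via aryne 20 (not isolated)
Conditions: i-PrMgCl·LiCl (1.05 equiv), THF, −78 → −10 °C
Reagents that add atoms: none
Why: Proposed new method: iodine–magnesium exchange on 15 gives the ortho-triflyloxy arylmagnesium 19, which on warming loses MgCl(OTf) to give the C4a≡C8a aryne 20 (tetralone numbering); the electron-rich CH of silyl enol ether 18 attacks C4a, the aryne carbon meta to the benzyloxy group, and the resulting C8a carbanion closes on the silyloxy-stabilised cyclobutyl cation, a stepwise polar [2+2] that forms C4–C4a and C1–C8a in one event. The closest known reactions are the regioselective [2+2] cycloadditions of 3-alkoxybenzynes (generated from 2-iodoaryl triflates with organometallic reagents) with ketene silyl acetals and the aryne–enolate ring expansion of cyclic ketones; the untested element is a 1-silyloxycyclobutene as the 2π partner, which must give a benzo-fused bicyclo[2.2.0]hexane. The new four-membered ring closes in a 4-exo-trig mode onto the oxocarbenium carbon and is necessarily cis-fused to the cyclobutane. The two new stereocentres (C1 and C4) are set by approach of the aryne anti to the C3 benzyloxy group but are both erased in step 13, whereas C3 is carried unchanged from 18. The step needs regioselectivity, which the inductive polarisation of the aryne by the C8 benzyloxy group should secure against the steric bias of the C5 pyranonyl group; it needs chemoselectivity for [2+2] over ene-type arylation, oxygen-to-carbon silyl transfer and Diels–Alder capture by the pyranone diene, which the strained, polarised enol ether used in excess should favour; and it needs fluoride-free aryne generation, so that neither 18 nor 21 is desilylated to a β-benzyloxy enolate.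

Step 13
Reactants: 21 (cycloadduct, used crude)
Product: 24 (3R)-3,8-bis(benzyloxy)-5-[4-(benzyloxy)-2-oxo-2H-pyran-6-yl]-6-(3-methylbutyl)-3,4-dihydronaphthalen-1(2H)-one, via cyclobutanol 22 (not isolated), via dienol 23 (not isolated)
Conditions: Bu4NF, AcOH (1:1), THF, −40 → 0 °C
Reagents that add atoms: none
Why: Buffered desilylation gives the strained benzocyclobutenol, whose alkoxide should undergo retro-aldol-type cleavage of the C1–C4 bond with release of the strain of both four-membered rings, and protonation of the resulting dienolate by way of the dienol and its 1,5-hydrogen shift gives the tetralone (Caubère-type ring expansion of a ring-fused benzocyclobutenol) without touching C3.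

Step 14
Reactants: 24 (tris-benzyl ether)
Product: 25 (3R)-3,8-dihydroxy-5-(4-hydroxy-2-oxo-2H-pyran-6-yl)-6-(3-methylbutyl)-3,4-dihydronaphthalen-1(2H)-one
Conditions: H2 (1 atm), Pd/C, EtOAc–MeOH, rt
Reagents that add atoms: none
Why: Palladium-catalysed hydrogenolysis should remove the aryl, pyranonyl and secondary alkyl benzyl ethers in one neutral operation, avoiding the acid or base that would dehydrate the β-hydroxy ketone to a naphthol.

**Compound list**

1 | 3,5-dimethoxybenzyl bromide | COc1cc(CBr)cc(OC)c1 | starting material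
2 | isobutylmagnesium bromide | CC(C)C[Mg]Br | starting material
3 | 1,3-dimethoxy-5-(3-methylbutyl)benzene | COc1cc(CCC(C)C)cc(OC)c1 | intermediate
4 | 5-(3-methylbutyl)benzene-1,3-diol | CC(C)CCc1cc(O)cc(O)c1 | intermediate
5 | 2-iodo-5-(3-methylbutyl)benzene-1,3-diol | CC(C)CCc1cc(O)c(I)c(O)c1 | intermediate
6 | 2,4-dihydroxy-3-iodo-6-(3-methylbutyl)benzaldehyde | CC(C)CCc1cc(O)c(I)c(O)c1C=O | intermediate
7 | 4-(benzyloxy)-2-hydroxy-3-iodo-6-(3-methylbutyl)benzaldehyde | CC(C)CCc1cc(OCc2ccccc2)c(I)c(O)c1C=O | intermediate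
8 | 3-(benzyloxy)-6-formyl-2-iodo-5-(3-methylbutyl)phenyl trifluoromethanesulfonate | CC(C)CCc1cc(OCc2ccccc2)c(I)c(OS(=O)(=O)C(F)(F)F)c1C=O | intermediate
9 | 2,2,6-trimethyl-4H-1,3-dioxin-4-one | CC1=CC(=O)OC(C)(C)O1 | starting material
10 | lithium 2,2-dimethyl-6-methylidene-6H-1,3-dioxin-4-olate (dienolate of 9) | C=C1C=C(O[Li])OC(C)(C)O1 | intermediate (not isolated)
11 | 3-(benzyloxy)-6-[2-(2,2-dimethyl-4-oxo-4H-1,3-dioxin-6-yl)-1-hydroxyethyl]-2-iodo-5-(3-methylbutyl)phenyl trifluoromethanesulfonate (racemic) | CC(C)CCc1cc(OCc2ccccc2)c(I)c(OS(=O)(=O)C(F)(F)F)c1C(O)CC1=CC(=O)OC(C)(C)O1 | intermediate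
12 | 3-(benzyloxy)-6-[2-(2,2-dimethyl-4-oxo-4H-1,3-dioxin-6-yl)acetyl]-2-iodo-5-(3-methylbutyl)phenyl trifluoromethanesulfonate | CC(C)CCc1cc(OCc2ccccc2)c(I)c(OS(=O)(=O)C(F)(F)F)c1C(=O)CC1=CC(=O)OC(C)(C)O1 | intermediate
13 | acylketene: 5-aryl-pent-1-ene-1,3,5-trione with the aryl group of 12 | CC(C)CCc1cc(OCc2ccccc2)c(I)c(OS(=O)(=O)C(F)(F)F)c1C(=O)CC(=O)C=C=O | intermediate (not isolated)
14 | 3-(benzyloxy)-6-(4-hydroxy-2-oxo-2H-pyran-6-yl)-2-iodo-5-(3-methylbutyl)phenyl trifluoromethanesulfonate | CC(C)CCc1cc(OCc2ccccc2)c(I)c(OS(=O)(=O)C(F)(F)F)c1C1=CC(O)=CC(=O)O1 | intermediate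
15 | 3-(benzyloxy)-6-[4-(benzyloxy)-2-oxo-2H-pyran-6-yl]-2-iodo-5-(3-methylbutyl)phenyl trifluoromethanesulfonate | CC(C)CCc1cc(OCc2ccccc2)c(I)c(OS(=O)(=O)C(F)(F)F)c1C1=CC(OCc2ccccc2)=CC(=O)O1 | intermediate
16 | 3-(benzyloxy)cyclobutan-1-one | O=C1CC(OCc2ccccc2)C1 | starting material
17 | lithium (S)-3-(benzyloxy)cyclobut-1-en-1-olate | [Li]OC1=C[C@@H](OCc2ccccc2)C1 | intermediate (not isolated)
18 | (S)-{[3-(benzyloxy)cyclobut-1-en-1-yl]oxy}trimethylsilane | C[Si](C)(C)OC1=C[C@@H](OCc2ccccc2)C1 | intermediate
19 | arylmagnesium chloride from 15 (Mg in place of iodine, ortho to the triflate) | CC(C)CCc1cc(OCc2ccccc2)c([Mg]Cl)c(OS(=O)(=O)C(F)(F)F)c1C1=CC(OCc2ccccc2)=CC(=O)O1 | intermediate (not isolated)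
20 | aryne: 3-(benzyloxy)-6-[4-(benzyloxy)-2-oxo-2H-pyran-6-yl]-5-(3-methylbutyl)-1,2-didehydrobenzene | CC(C)CCC1=C(C2=CC(OCc3ccccc3)=CC(=O)O2)C#CC(OCc2ccccc2)=C1 | intermediate (not isolated)
21 | 3,9-bis(benzyloxy)-6-[4-(benzyloxy)-2-oxo-2H-pyran-6-yl]-5-(3-methylbutyl)-1-(trimethylsilyloxy)tricyclo[6.2.0.0(2,7)]deca-2,4,6-triene; cis ring fusion at C1–C8, aryl bonds anti to the C9 benzyloxy group, C9 configuration carried over from 18 | CC(C)CCc1cc(OCc4ccccc4)c2c(c1C5=CC(OCc6ccccc6)=CC(=O)O5)[C@@H]3[C@@H](OCc7ccccc7)C[C@]23O[Si](C)(C)C | intermediate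
22 | the free cyclobutanol of 21 (tricyclo[6.2.0.0(2,7)]deca-2,4,6-trien-1-ol, same substituents and configuration) | CC(C)CCc1cc(OCc4ccccc4)c2c(c1C5=CC(OCc6ccccc6)=CC(=O)O5)[C@@H]3[C@@H](OCc7ccccc7)C[C@]23O | intermediate (not isolated)
23 | dienol tautomer of 24: 3,8-bis(benzyloxy)-5-[4-(benzyloxy)-2-oxo-2H-pyran-6-yl]-6-(3-methylbutyl)-2,3-dihydronaphthalen-1-ol, C3 configured as in 24 | OC1=C2C(OCc3ccccc3)=CC(CCC(C)C)=C(C4=CC(OCc5ccccc5)=CC(=O)O4)C2=C[C@@H](OCc6ccccc6)C1 | intermediate (not isolated)
24 | (3R)-3,8-bis(benzyloxy)-5-[4-(benzyloxy)-2-oxo-2H-pyran-6-yl]-6-(3-methylbutyl)-3,4-dihydronaphthalen-1(2H)-one | CC(C)CCc1cc(OCc3ccccc3)c2c(c1C4=CC(OCc5ccccc5)=CC(=O)O4)C[C@@H](OCc6ccccc6)CC2=O | intermediate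
25 | (3R)-3,8-dihydroxy-5-(4-hydroxy-2-oxo-2H-pyran-6-yl)-6-(3-methylbutyl)-3,4-dihydronaphthalen-1(2H)-one | CC(C)CCc1cc(O)c2c(c1-c1cc(O)cc(=O)o1)C[C@@H](O)CC2=O | target

**Step count and risks**

Total step count: 14. Longest linear sequence: 13 steps (steps 1–10, 12, 13, 14); step 11 is a one-step side branch.

The three steps most likely to fail:

1. Step 12 (Proposed new method). The aryne may be consumed by other channels: ene-type arylation of the enol ether, oxygen-to-carbon silyl transfer in the zwitterion, Diels–Alder capture by the pyranone of a second molecule, or addition of the enol ether at C8a if the pyranonyl group overrides the alkoxy polarisation. The fallback uses known chemistry and sets out from 15. The aryne 20 is generated as in step 12 but in the presence of the sodium enolate of methyl acetoacetate (NaH, THF). By aryne acyl-alkylation (insertion into the C–C bond of a β-keto ester, with the same alkoxy-directed regiochemistry) this should give methyl 2-[2-acetyl-3-(benzyloxy)-6-[4-(benzyloxy)-2-oxo-2H-pyran-6-yl]-5-(3-methylbutyl)phenyl]acetate F1. LiN(SiMe3)2 (THF, −78 → 0 °C) should then close ring B by Dieckmann-type condensation and tautomerisation to 8-(benzyloxy)-5-[4-(benzyloxy)-2-oxo-2H-pyran-6-yl]-6-(3-methylbutyl)naphthalene-1,3-diol F2. Hydrogenolysis (H2, Pd/C) should give the air-sensitive 5-(4-hydroxy-2-oxo-2H-pyran-6-yl)-6-(3-methylbutyl)naphthalene-1,3,8-triol F3. Its 3-keto tautomer would be reduced under argon by the NADPH-dependent tetrahydroxynaphthalene reductase (glucose and glucose dehydrogenase for cofactor recycling), the enzymatic dearomatising reduction that converts 1,3,8-trihydroxynaphthalene into (R)-vermelone. The route is rejoined at 25.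

2. Step 11. The lithium enolate may lose benzyloxide by β-elimination before it is silylated, or the chiral base may discriminate poorly between the two enantiotopic methylene groups of an oxygen-substituted cyclobutanone. The fallback sets out from 16 and gives up asymmetric induction for resolution. Soft enolisation (Me3SiOSO2CF3, Et3N, CH2Cl2, 0 °C), which never forms a free enolate, should give 18 together with its enantiomer, (R)-{[3-(benzyloxy)cyclobut-1-en-1-yl]oxy}trimethylsilane F4. Steps 12 and 13 on this racemate should give 21 together with the mirror-image cycloadduct F5, and from it, by way of the mirror-image cyclobutanol F6 and the mirror-image dienol F7 (neither isolated), 24 together with the (3S)-tetralone F8. Preparative chromatography on a chiral stationary phase then separates the enantiomers, and the route is rejoined at 24.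

3. Step 13. The dienolate formed on ring opening may expel benzyloxide from C3 (E1cB) faster than it is protonated, which would aromatise ring B to a 1-naphthol; the product 24 is open to the same loss on prolonged exposure to base. The fallback sets out from 21 and replaces the anionic cleavage by a radical one. Desilylation under acidic buffering (HF·pyridine, pyridine, THF, 0 °C) should allow the cyclobutanol 22 to be isolated. Redox-neutral ring opening of this aryl cycloalkanol by proton-coupled electron transfer ([Ir(dF(CF3)ppy)2(5,5'-d(CF3)bpy)]PF6, 2,4,6-collidine, thiophenol as hydrogen-atom donor, blue light, CH2Cl2) then generates the alkoxy radical, whose β-scission of the C1–C4 bond gives a benzylic radical that is reduced by the thiol. No carbanion β to the benzyloxy group is formed, and the route is rejoined at 24.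

**Further compounds**

F1 | step 12 | methyl 2-[2-acetyl-3-(benzyloxy)-6-[4-(benzyloxy)-2-oxo-2H-pyran-6-yl]-5-(3-methylbutyl)phenyl]acetate | CC(C)CCc1cc(OCc2ccccc2)c(C(C)=O)c(CC(=O)OC)c1C1=CC(OCc2ccccc2)=CC(=O)O1
F2 | step 12 | 8-(benzyloxy)-5-[4-(benzyloxy)-2-oxo-2H-pyran-6-yl]-6-(3-methylbutyl)naphthalene-1,3-diol | CC(C)CCc1cc(OCc3ccccc3)c2c(O)cc(O)cc2c1C4=CC(OCc5ccccc5)=CC(=O)O4
F3 | step 12 | 5-(4-hydroxy-2-oxo-2H-pyran-6-yl)-6-(3-methylbutyl)naphthalene-1,3,8-triol | CC(C)CCc1cc(O)c2c(O)cc(O)cc2c1C3=CC(O)=CC(=O)O3
F4 | step 11 | (R)-{[3-(benzyloxy)cyclobut-1-en-1-yl]oxy}trimethylsilane | C[Si](C)(C)OC1=C[C@H](OCc2ccccc2)C1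
F5 | step 11 | enantiomer of cycloadduct 21 | CC(C)CCc1cc(OCc4ccccc4)c2c(c1C5=CC(OCc6ccccc6)=CC(=O)O5)[C@H]3[C@H](OCc7ccccc7)C[C@@]23O[Si](C)(C)C
F6 | step 11 | enantiomer of cyclobutanol 22 (not isolated) | CC(C)CCc1cc(OCc4ccccc4)c2c(c1C5=CC(OCc6ccccc6)=CC(=O)O5)[C@H]3[C@H](OCc7ccccc7)C[C@@]23O
F7 | step 11 | enantiomer of dienol 23 (not isolated) | OC1=C2C(OCc3ccccc3)=CC(CCC(C)C)=C(C4=CC(OCc5ccccc5)=CC(=O)O4)C2=C[C@H](OCc6ccccc6)C1
F8 | step 11 | (3S)-3,8-bis(benzyloxy)-5-[4-(benzyloxy)-2-oxo-2H-pyran-6-yl]-6-(3-methylbutyl)-3,4-dihydronaphthalen-1(2H)-one | CC(C)CCc1cc(OCc3ccccc3)c2c(c1C4=CC(OCc5ccccc5)=CC(=O)O4)C[C@H](OCc6ccccc6)CC2=O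
F0 | step 13 | none | none
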